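## The problem

CNP0271389.1 is a 3,8''-linked biflavonoid. A naringenin-type flavanone (rings A, C and B; O1, C2–C8a, C1'–C6') carries at C3 the carbon C8'' of an apigenin-type flavone (rings A'', C'' and B''; its aryl ring is numbered C1'''–C6'''), and O7'' of the flavone is a hydrogen sulfate. The only stereocentres are C2 (R) and C3 (S), trans on ring C. C3 is α to the C4 ketone and benzylic, so it epimerises readily and settles trans to the C2 aryl group; C2 is therefore the centre that must be set absolutely, and C3 follows from it. C2 is in turn lost by base-induced retro-oxa-Michael opening to the chalcone, which restricts every operation after ring C is closed. The aryl sulfate is acid-labile and very polar, and it is one of six phenolic oxygens, so it has to be introduced late, on the only free phenol, and meet only neutral or weakly basic reagents afterwards. Ring A'' is a pentasubstituted benzene (only C6'' bears hydrogen) whose three oxygens end in three different states: O1'' in the pyranone, O5'' as the chelated phenol, O7'' as the sulfate, with C8'', the carbon bound to C3, between O1'' and O7''. This O–C(C)–C(O) array with a third oxygen para to C8'' is exactly what a cyclobutenone/siloxyalkyne benzannulation delivers: the alkyne carbons become C8'' and C7'', the ketene carbonyl becomes C8a''–O1'', and a 3-alkoxy group of the cyclobutenone becomes O5''.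

## Retrosynthesis

**Endgame.** Target 27 is traced to the tetrabenzyl ether 26 by cutting four O–benzyl bonds, then to phenol 25 by cutting the O7''–S bond, then to silyl ether 24 by cutting O7''–Si. Benzyl ethers are chosen because their removal is neutral and leaves sulfate, flavone and the C2 stereocentre alone. Sulfation is placed on 25 because O7''–H is then the only non-chelated phenol. The forward steps must avoid any base stronger than pyridine.

**Ring C.** In 24 the O1–C2 bond is cut to give the α-aryl-2'-hydroxychalcone 23. The neighbouring cut, C2–C3 by an aldol on a preformed aryl ether, would need two stereocentres set in an open chain that eliminates easily. The O1–C2 cut asks only for facial control at C2, and C3 then equilibrates to trans. The forward reaction must be a 6-endo oxa-Michael addition under catalyst control, and the silyl group on O7'' has to stay in place so that this oxygen cannot close a five-membered ring onto the same enone.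

**C2=C3.** Chalcone 23 is cut at the C2=C3 double bond into deoxybenzoin 21 and 4-(benzyloxy)benzaldehyde 22. This is a Knoevenagel condensation on a doubly activated methylene; it must stop at the chalcone.

**Ring A of the flavanone.** Deoxybenzoin 21 comes from the tris-benzyl ketone 20 by chelation-controlled loss of one ortho benzyl group. Ketone 20 is cut at C4–C4a into arylacetic acid 17 and 1,3,5-tris(benzyloxy)benzene 18. The threefold symmetry of 18 removes the ortho/para ambiguity that acylation of a phloroglucinol mono-phenol would bring. No strong Lewis acid is needed, which protects the silyl ether.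

**The C3 handle.** Acid 17 is traced through aldehyde 16 to the 8-allylflavone 15 by oxidative cleavage of the allyl group. The allyl group is inert through the early steps and is the substituent the benzannulation installs at C8''.

**Flavone.** Phenol 15 comes from the 5''-ethyl ether 14 by peri dealkylation, done while only one benzyl ether is present and before any stereocentre exists. Flavone 14 is cut at C2''–C3'' and O1''–C2'' (Baker–Venkataraman) into acetophenone 11 and 4-(benzyloxy)benzoyl chloride 12. Acetophenone 11 is cut at C4''–C4a'' to phenol 10. The ethyl ether blocks O5'', so the pyranone can only close through O1''.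

**Ring A''.** Phenol 10 is cut into 3-ethoxycyclobut-2-en-1-one 5 and siloxyalkyne 4, which comes from pent-1-en-4-yne 1. The neighbouring option is Claisen rearrangement or electrophilic substitution on a phloroglucinol-derived flavone. That leaves C6''/C8'' ambiguity and the risk of Wessely–Moser scrambling. The benzannulation fixes the position of every substituent and the state of every oxygen by construction.

## Roads not taken

**Alternative 1:** aryne insertion into an α-(flavon-8-yl)cinnamic acid.
- Cut: O1–C8a and C4–C4a of the flavanone.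
- Forward step: with CsF the carboxylate of acrylic acid A1 adds to 3,5-bis(benzyloxy)benzyne A2, and the aryl anion attacks the acyl carbon to give chalcone A3; no ring closes.
- Merits: two bonds form without acid, and the free 2'-phenol chalcone appears without an amine. That avoids the premature-cyclisation risk of step 10 here and is one operation shorter than steps 8–10.
- Weak points: arynes and carboxylates usually stop at O-arylation, and the acyl shift onto a hindered, conjugated acyl group is the disfavoured branch. Fluoride rules out silyl protection at O7''. The aryne precursor costs several steps.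
- Comparison: A3 still needs the same enantioselective oxa-Michael closure, and A1 still needs a ring A'' with differentiated oxygens, which this alternative does not provide. The chosen plan sets against it a commercial symmetric arene, three well-known reactions and a silyl group that comes free with the key step.

**Alternative 2:** lactone tether on O7''.
- Cut: C4–C4a.
- Forward step: BF3·OEt2 or Sc(OTf)3 activates the benzofuranone carbonyl of A4; the tethered 3,5-bis(benzyloxy)phenyl ether attacks ortho to its oxygen, closing ring C and releasing the O7'' phenol in A5.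
- Merits: ring closure and unmasking of the sulfation site coincide, so no protecting group is spent on O7'' and the endgame is one step shorter. In that respect it is better than the chosen plan.
- Weak points: A4 must already carry both stereocentres. Its C3–H is a very acidic benzofuranone α-hydrogen with a β-aryloxy leaving group, so epimerisation and E1cB loss of the phenol threaten. The Lewis acid meets a benzylic aryl ether at C2 that can ionise. An aryl ester is a weak acylating agent.
- Comparison: the chosen plan forms the stereocentres late, in a ring closure that funnels to the trans ketone, and never exposes them to a Lewis acid.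

**Alternative 3:** ortho-quinone methide cycloaddition.
- Cut: C3–C4 and O1–C2.
- Forward step: a chiral Brønsted acid converts aldehyde A6 and trimethyl orthoformate into quinone methide A8, which adds across stilbene A7 to give the 2,3-trans-4-methoxyflavan A9.
- Merits: it is the most convergent road. Ring C and both stereocentres arise in one catalytic step of an established reaction class, trans follows from the alkene geometry, no enolisable ketone is present, and the sulfate is already in place as its trichloroethyl ester. Its stereo-determining step rests on firmer precedent than step 11 here.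
- Weak points: the 2π partner is a hindered 1,2-diarylethene conjugated to an electron-poor flavone, far less nucleophilic than the styrenes and enol ethers used in such cycloadditions. C4 must afterwards be oxidised from ether to ketone. A7 again presupposes a differentiated, C8''-functionalised flavone.
- Comparison: the chosen plan needs no oxidation-state correction at C4, uses the native reactivity of a 2'-hydroxychalcone, and keeps a racemic fallback through the same intermediates.

Key step: step 2

Remark on the chemistry: sulfate-bearing compounds are handled as sodium salts and written as neutral hydrogen sulfates; the free acid of the target is released by H+ exchange in the cold.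
Remark on the chemistry: 3-ethoxycyclobut-2-en-1-one, 4-(benzyloxy)benzoyl chloride and 1,3,5-tris(benzyloxy)benzene are taken as catalogue compounds.

## Route

Step 1
Reactants: 1 pent-1-en-4-yne
Product: 4 triisopropyl(pent-4-en-1-yn-1-yloxy)silane, via lithium pent-4-en-1-yn-1-ide 2 (not isolated), via lithium pent-4-en-1-yn-1-olate 3 (not isolated)
Conditions: LiN(SiMe3)2, THF, −78 °C; LiOOt-Bu (from t-BuOOH and LiN(SiMe3)2), −78 → 0 °C; i-Pr3SiOSO2CF3, −78 °C → rt
Reagents that add atoms: tert-butyl hydroperoxide (used as its lithium salt), CC(C)(C)OO; triisopropylsilyl trifluoromethanesulfonate, CC(C)[Si](C(C)C)(C(C)C)OS(=O)(=O)C(F)(F)F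
Why: Oxygenation of a lithium acetylide by lithium tert-butyl peroxide to the ynolate and O-silylation with a bulky silyl triflate is the standard route to triisopropylsiloxyalkynes; the amide base removes only the acetylenic hydrogen and leaves the allylic/propargylic CH2 alone.

Step 2
Reactants: 5 3-ethoxycyclobut-2-en-1-one; 4 triisopropyl(pent-4-en-1-yn-1-yloxy)silane
Product: 10 2-allyl-5-ethoxy-3-(triisopropylsilyloxy)phenol, via 3-ethoxybuta-1,3-dien-1-one 6 (not isolated), via vinylcyclobutenone 7 (not isolated), via dienylketene 8 (not isolated), via cyclohexadienone tautomer 9 (not isolated)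
Conditions: 4 (1.3 equiv), toluene (dilute), 80 °C then 110 °C, sealed vessel
Reagents that add atoms: none
Why: Thermal four-electron electrocyclic opening of 5 gives ethoxyvinylketene 6, which undergoes a regioselective [2+2] cycloaddition with siloxyalkyne 4 to vinylcyclobutenone 7; a second four-electron opening gives dienylketene 8, six-electron electrocyclisation gives dienone 9, and tautomerisation gives phenol 10. The closest known reaction is the Danheiser benzannulation of cyclobutenones with trialkylsiloxyalkynes to resorcinol monosilyl ethers, and the 3-alkoxy group on the cyclobutenone is the only extension. The [2+2] step forms C8''–C8a'' and C6''–C7''; the six-membered carbocycle then closes by thermal disrotatory six-electron electrocyclisation of 8, which makes the C4a''–C8a'' bond. No stereocentre is formed. The step needs one regiochemistry in the ketene–alkyne cycloaddition, and the polarisation of both partners secures it: the electrophilic ketene carbonyl carbon bonds to the nucleophilic alkyne carbon that bears the allyl group. The allyl carbon therefore lies between the free hydroxyl (O1'') and the silyloxy group (O7''), and the ethoxy group (O5'') is para to it. Dilution, a modest excess of 4 and staged heating should limit ketene dimerisation and acylation of the product phenol by 6.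

Step 3
Reactants: 10 2-allyl-5-ethoxy-3-(triisopropylsilyloxy)phenol
Product: 11 1-[3-allyl-6-ethoxy-2-hydroxy-4-(triisopropylsilyloxy)phenyl]ethan-1-one
Conditions: AcCl (1.2 equiv), TiCl4 (1.2 equiv), CH2Cl2, −40 → 0 °C; aq. HCl
Reagents that add atoms: acetyl chloride, CC(=O)Cl
Why: Friedel–Crafts C-acetylation of a phloroglucinol-type ring, delivered by the titanium phenoxide to the only free ortho position (the future C4a''); the other free carbon is para to the phenol and wedged between the triisopropylsilyloxy and ethoxy groups, so chelation and sterics point the same way.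

Step 4
Reactants: 11 1-[3-allyl-6-ethoxy-2-hydroxy-4-(triisopropylsilyloxy)phenyl]ethan-1-one; 12 4-(benzyloxy)benzoyl chloride
Product: 14 8-allyl-2-[4-(benzyloxy)phenyl]-5-ethoxy-7-(triisopropylsilyloxy)-4H-chromen-4-one, via 1,3-diketone 13 (not isolated)
Conditions: LiN(SiMe3)2 (3.2 equiv), THF, −78 → −10 °C; 12, −78 °C → rt; crude 13, p-TsOH·H2O (10 mol%), toluene, 80 °C
Reagents that add atoms: none
Why: Baker–Venkataraman flavone synthesis: the lithium phenoxide–enolate is aroylated to 1,3-diketone 13, which cyclodehydrates under mild acid through the only free phenol, so O1'' is fixed while the ethyl ether blocks O5''.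

Step 5
Reactants: 14 8-allyl-2-[4-(benzyloxy)phenyl]-5-ethoxy-7-(triisopropylsilyloxy)-4H-chromen-4-one
Product: 15 8-allyl-2-[4-(benzyloxy)phenyl]-5-hydroxy-7-(triisopropylsilyloxy)-4H-chromen-4-one
Conditions: BCl3 (1.1 equiv), CH2Cl2, −78 → 0 °C; MeOH, aq. NaHCO3
Reagents that add atoms: none
Why: Chelation-controlled peri dealkylation: the single equivalent of BCl3 is captured by the basic pyranone carbonyl and the neighbouring ethoxy oxygen, and chloride removes the ethyl group; the benzyl and silyl ethers sit on weakly basic vinylogous-ester oxygens and should meet no free BCl3.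

Step 6
Reactants: 15 8-allyl-2-[4-(benzyloxy)phenyl]-5-hydroxy-7-(triisopropylsilyloxy)-4H-chromen-4-one
Product: 16 2-{2-[4-(benzyloxy)phenyl]-5-hydroxy-4-oxo-7-(triisopropylsilyloxy)-4H-chromen-8-yl}acetaldehyde
Conditions: OsO4 (2 mol%), NaIO4 (4 equiv), 2,6-lutidine, 1,4-dioxane/H2O, rt
Reagents that add atoms: osmium tetroxide, O=[Os](=O)(=O)=O; sodium periodate (terminal oxidant), [Na+].[O-]I(=O)(=O)=O
Why: Lemieux–Johnson cleavage: the terminal alkene is dihydroxylated far faster than the electron-poor trisubstituted C2''=C3'' bond, and periodate cleaves the diol.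

Step 7
Reactants: 16 2-{2-[4-(benzyloxy)phenyl]-5-hydroxy-4-oxo-7-(triisopropylsilyloxy)-4H-chromen-8-yl}acetaldehyde
Product: 17 2-{2-[4-(benzyloxy)phenyl]-5-hydroxy-4-oxo-7-(triisopropylsilyloxy)-4H-chromen-8-yl}acetic acid
Conditions: NaClO2, NaH2PO4, 2-methylbut-2-ene, t-BuOH/THF/H2O, 0 °C → rt
Reagents that add atoms: sodium chlorite, [Na+].[O-]Cl=O
Why: Pinnick oxidation takes the enolisable arylacetaldehyde to the acid without touching phenol, silyl ether or enone; 2-methylbut-2-ene scavenges hypochlorous acid.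

Step 8
Reactants: 17 2-{2-[4-(benzyloxy)phenyl]-5-hydroxy-4-oxo-7-(triisopropylsilyloxy)-4H-chromen-8-yl}acetic acid; 18 1,3,5-tris(benzyloxy)benzene
Product: 20 2-[4-(benzyloxy)phenyl]-5-hydroxy-8-{2-oxo-2-[2,4,6-tris(benzyloxy)phenyl]ethyl}-7-(triisopropylsilyloxy)-4H-chromen-4-one, via mixed trifluoroacetic anhydride 19 (not isolated)
Conditions: (CF3CO)2O (1.3 equiv), CH2Cl2, 0 °C; then 18 (1.2 equiv), 0 °C → rt
Reagents that add atoms: none
Why: Friedel–Crafts acylation through mixed anhydride 19; the symmetric, very electron-rich tris-ether has three equivalent positions, so no regiochemistry arises and no strong Lewis acid is needed, which spares the silyl ether.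

Step 9
Reactants: 20 2-[4-(benzyloxy)phenyl]-5-hydroxy-8-{2-oxo-2-[2,4,6-tris(benzyloxy)phenyl]ethyl}-7-(triisopropylsilyloxy)-4H-chromen-4-one
Product: 21 8-{2-[2,4-bis(benzyloxy)-6-hydroxyphenyl]-2-oxoethyl}-2-[4-(benzyloxy)phenyl]-5-hydroxy-7-(triisopropylsilyloxy)-4H-chromen-4-one
Conditions: MgBr2·OEt2 (3 equiv), toluene/Et2O, 60 °C; aq. HCl
Reagents that add atoms: none
Why: Chelation-controlled debenzylation: magnesium bromide binds the ketone and one ortho benzyloxy oxygen and bromide removes that benzyl group only; the resulting magnesium phenoxide chelate protects the second ortho ether, and the remote benzyl ethers are not activated.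

Step 10
Reactants: 21 8-{2-[2,4-bis(benzyloxy)-6-hydroxyphenyl]-2-oxoethyl}-2-[4-(benzyloxy)phenyl]-5-hydroxy-7-(triisopropylsilyloxy)-4H-chromen-4-one; 22 4-(benzyloxy)benzaldehyde
Product: 23 (E)-1-[2,4-bis(benzyloxy)-6-hydroxyphenyl]-3-[4-(benzyloxy)phenyl]-2-{2-[4-(benzyloxy)phenyl]-5-hydroxy-4-oxo-7-(triisopropylsilyloxy)-4H-chromen-8-yl}prop-2-en-1-one
Conditions: piperidine (20 mol%), AcOH (40 mol%), toluene, 4 Å molecular sieves, 70 °C
Reagents that add atoms: none
Why: Knoevenagel condensation of the doubly activated methylene with the aromatic aldehyde through the piperidinium iminium ion; buffered aprotic conditions of the kind that leave 2'-hydroxyaryl alkylidene ketones uncyclised are used so that ring closure is left to the chiral catalyst.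

Step 11
Reactants: 23 (E)-1-[2,4-bis(benzyloxy)-6-hydroxyphenyl]-3-[4-(benzyloxy)phenyl]-2-{2-[4-(benzyloxy)phenyl]-5-hydroxy-4-oxo-7-(triisopropylsilyloxy)-4H-chromen-8-yl}prop-2-en-1-one
Product: 24 (2R,3S)-5,7-bis(benzyloxy)-2-[4-(benzyloxy)phenyl]-3-{2-[4-(benzyloxy)phenyl]-5-hydroxy-4-oxo-7-(triisopropylsilyloxy)-4H-chromen-8-yl}chroman-4-one
Conditions: 1-[3,5-bis(trifluoromethyl)phenyl]-3-[(8α,9S)-6′-methoxycinchonan-9-yl]thiourea (10 mol%), toluene, −20 °C → rt; filtration through acid-washed silica
Reagents that add atoms: none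
Why: Proposed new method: enantioselective 6-endo-trig oxa-Michael cyclisation of an α-aryl-2'-hydroxychalcone under bifunctional cinchona–thiourea catalysis, in which the quinuclidine nitrogen should deprotonate the chelated 2'-phenol while the thiourea N–H bonds hold the enone carbonyl, so that the phenoxide adds to one face of C2 within a chiral ion pair; C3 is then protonated and any cis isomer equilibrates through the enol to the trans ketone; the closest known reaction is the cinchona–thiourea-catalysed oxa-Michael cyclisation of 2'-hydroxyaryl alkylidene β-keto esters to 3-carboxyflavanones, from which this substrate differs by an aryl group in place of the ester; the sense of induction has to be established, and the pseudoenantiomeric quinidine-derived catalyst is available if the (2S,3R) series is favoured.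

Step 12
Reactants: 24 (2R,3S)-5,7-bis(benzyloxy)-2-[4-(benzyloxy)phenyl]-3-{2-[4-(benzyloxy)phenyl]-5-hydroxy-4-oxo-7-(triisopropylsilyloxy)-4H-chromen-8-yl}chroman-4-one
Product: 25 (2R,3S)-5,7-bis(benzyloxy)-2-[4-(benzyloxy)phenyl]-3-{2-[4-(benzyloxy)phenyl]-5,7-dihydroxy-4-oxo-4H-chromen-8-yl}chroman-4-one
Conditions: HF·pyridine, pyridine/THF, 0 °C → rt
Reagents that add atoms: none
Why: Fluoride cleaves the aryl silyl ether under acidic-to-neutral conditions that cause neither enolisation at C3 nor retro-oxa-Michael opening at C2; the only non-chelated phenol of the molecule is released.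

Step 13
Reactants: 25 (2R,3S)-5,7-bis(benzyloxy)-2-[4-(benzyloxy)phenyl]-3-{2-[4-(benzyloxy)phenyl]-5,7-dihydroxy-4-oxo-4H-chromen-8-yl}chroman-4-one
Product: 26 8-{(2R,3S)-5,7-bis(benzyloxy)-2-[4-(benzyloxy)phenyl]-4-oxochroman-3-yl}-2-[4-(benzyloxy)phenyl]-5-hydroxy-4-oxo-4H-chromen-7-yl hydrogen sulfate
Conditions: SO3·pyridine (5 equiv), pyridine, rt; Na+-form cation-exchange resin
Reagents that add atoms: sulfur trioxide–pyridine complex, [O-]S(=O)(=O)[n+]1ccccc1
Why: O-Sulfation of a phenol with SO3·pyridine; O7''–H is the only free non-chelated phenol, the 5''-hydroxyl is locked in a hydrogen bond to the pyranone carbonyl and should not react, and pyridine is too weak a base to open or epimerise the flavanone.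

Step 14
Reactants: 26 8-{(2R,3S)-5,7-bis(benzyloxy)-2-[4-(benzyloxy)phenyl]-4-oxochroman-3-yl}-2-[4-(benzyloxy)phenyl]-5-hydroxy-4-oxo-4H-chromen-7-yl hydrogen sulfate
Product: 27 8-[(2R,3S)-5,7-dihydroxy-2-(4-hydroxyphenyl)-4-oxochroman-3-yl]-5-hydroxy-2-(4-hydroxyphenyl)-4-oxo-4H-chromen-7-yl hydrogen sulfate
Conditions: H2 (1 atm), Pd/C (10 wt% Pd), THF/MeOH, rt; H+-form cation-exchange resin, 0 °C
Reagents that add atoms: none
Why: Hydrogenolysis of the four aryl benzyl ethers over palladium on carbon under neutral conditions; aryl sulfate monoesters, the flavone double bond and the flavanone C2–O1 bond should survive short exposure at one atmosphere, and no base is present that could racemise C2.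

## Compound list

1 | pent-1-en-4-yne | C=CCC#C | starting material
2 | lithium pent-4-en-1-yn-1-ide | [Li]C#CCC=C | intermediate
3 | lithium pent-4-en-1-yn-1-olate | [Li]OC#CCC=C | intermediate
4 | triisopropyl(pent-4-en-1-yn-1-yloxy)silane | C=CCC#CO[Si](C(C)C)(C(C)C)C(C)C | intermediate
5 | 3-ethoxycyclobut-2-en-1-one | CCOC1=CC(=O)C1 | starting material
6 | 3-ethoxybuta-1,3-dien-1-one (ethoxyvinylketene) | C=C(OCC)C=C=O | intermediate
7 | 2-allyl-4-(1-ethoxyvinyl)-3-(triisopropylsilyloxy)cyclobut-2-en-1-one (racemic) | O=C1C(CC=C)=C(O[Si](C(C)C)(C(C)C)C(C)C)C1C(=C)OCC | intermediate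
8 | (3E)-2-allyl-5-ethoxy-3-(triisopropylsilyloxy)hexa-1,3,5-trien-1-one (ketene and ethoxyvinyl termini cis) | O=C=C(CC=C)/C(O[Si](C(C)C)(C(C)C)C(C)C)=C\C(=C)OCC | intermediate
9 | 2-allyl-5-ethoxy-3-(triisopropylsilyloxy)cyclohexa-2,4-dien-1-one | O=C1CC(OCC)=CC(O[Si](C(C)C)(C(C)C)C(C)C)=C1CC=C | intermediate
10 | 2-allyl-5-ethoxy-3-(triisopropylsilyloxy)phenol | C=CCc1c(O)cc(OCC)cc1O[Si](C(C)C)(C(C)C)C(C)C | intermediate
11 | 1-[3-allyl-6-ethoxy-2-hydroxy-4-(triisopropylsilyloxy)phenyl]ethan-1-one | CC(=O)c1c(O)c(CC=C)c(O[Si](C(C)C)(C(C)C)C(C)C)cc1OCC | intermediate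
12 | 4-(benzyloxy)benzoyl chloride | O=C(Cl)c1ccc(OCc2ccccc2)cc1 | starting material
13 | 1-[3-allyl-6-ethoxy-2-hydroxy-4-(triisopropylsilyloxy)phenyl]-3-[4-(benzyloxy)phenyl]propane-1,3-dione | O=C(CC(=O)c1ccc(OCc2ccccc2)cc1)c1c(O)c(CC=C)c(O[Si](C(C)C)(C(C)C)C(C)C)cc1OCC | intermediate
14 | 8-allyl-2-[4-(benzyloxy)phenyl]-5-ethoxy-7-(triisopropylsilyloxy)-4H-chromen-4-one | O=c1cc(-c2ccc(OCc3ccccc3)cc2)oc2c(CC=C)c(O[Si](C(C)C)(C(C)C)C(C)C)cc(OCC)c12 | intermediate
15 | 8-allyl-2-[4-(benzyloxy)phenyl]-5-hydroxy-7-(triisopropylsilyloxy)-4H-chromen-4-one | O=c1cc(-c2ccc(OCc3ccccc3)cc2)oc2c(CC=C)c(O[Si](C(C)C)(C(C)C)C(C)C)cc(O)c12 | intermediate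
16 | 2-{2-[4-(benzyloxy)phenyl]-5-hydroxy-4-oxo-7-(triisopropylsilyloxy)-4H-chromen-8-yl}acetaldehyde | O=CCc1c(O[Si](C(C)C)(C(C)C)C(C)C)cc(O)c2c(=O)cc(-c3ccc(OCc4ccccc4)cc3)oc12 | intermediate
17 | 2-{2-[4-(benzyloxy)phenyl]-5-hydroxy-4-oxo-7-(triisopropylsilyloxy)-4H-chromen-8-yl}acetic acid | OC(=O)Cc1c(O[Si](C(C)C)(C(C)C)C(C)C)cc(O)c2c(=O)cc(-c3ccc(OCc4ccccc4)cc3)oc12 | intermediate
18 | 1,3,5-tris(benzyloxy)benzene | c1ccc(COc2cc(OCc3ccccc3)cc(OCc3ccccc3)c2)cc1 | starting material
19 | mixed anhydride of acid 17 with trifluoroacetic acid | O=C(Cc1c(O[Si](C(C)C)(C(C)C)C(C)C)cc(O)c2c(=O)cc(-c3ccc(OCc4ccccc4)cc3)oc12)OC(=O)C(F)(F)F | intermediate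
20 | 2-[4-(benzyloxy)phenyl]-5-hydroxy-8-{2-oxo-2-[2,4,6-tris(benzyloxy)phenyl]ethyl}-7-(triisopropylsilyloxy)-4H-chromen-4-one | O=C(Cc1c(O[Si](C(C)C)(C(C)C)C(C)C)cc(O)c2c(=O)cc(-c3ccc(OCc4ccccc4)cc3)oc12)c1c(OCc2ccccc2)cc(OCc2ccccc2)cc1OCc1ccccc1 | intermediate
21 | 8-{2-[2,4-bis(benzyloxy)-6-hydroxyphenyl]-2-oxoethyl}-2-[4-(benzyloxy)phenyl]-5-hydroxy-7-(triisopropylsilyloxy)-4H-chromen-4-one | O=C(Cc1c(O[Si](C(C)C)(C(C)C)C(C)C)cc(O)c2c(=O)cc(-c3ccc(OCc4ccccc4)cc3)oc12)c1c(O)cc(OCc2ccccc2)cc1OCc1ccccc1 | intermediate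
22 | 4-(benzyloxy)benzaldehyde | O=Cc1ccc(OCc2ccccc2)cc1 | starting material
23 | (E)-1-[2,4-bis(benzyloxy)-6-hydroxyphenyl]-3-[4-(benzyloxy)phenyl]-2-{2-[4-(benzyloxy)phenyl]-5-hydroxy-4-oxo-7-(triisopropylsilyloxy)-4H-chromen-8-yl}prop-2-en-1-one | O=C(c1c(O)cc(OCc2ccccc2)cc1OCc1ccccc1)/C(=C/c1ccc(OCc2ccccc2)cc1)c1c(O[Si](C(C)C)(C(C)C)C(C)C)cc(O)c2c(=O)cc(-c3ccc(OCc4ccccc4)cc3)oc12 | intermediate
24 | (2R,3S)-5,7-bis(benzyloxy)-2-[4-(benzyloxy)phenyl]-3-{2-[4-(benzyloxy)phenyl]-5-hydroxy-4-oxo-7-(triisopropylsilyloxy)-4H-chromen-8-yl}chroman-4-one (2,3-trans) | O=C1c2c(OCc3ccccc3)cc(OCc3ccccc3)cc2O[C@@H](c2ccc(OCc3ccccc3)cc2)[C@@H]1c1c(O[Si](C(C)C)(C(C)C)C(C)C)cc(O)c2c(=O)cc(-c3ccc(OCc4ccccc4)cc3)oc12 | intermediate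
25 | (2R,3S)-5,7-bis(benzyloxy)-2-[4-(benzyloxy)phenyl]-3-{2-[4-(benzyloxy)phenyl]-5,7-dihydroxy-4-oxo-4H-chromen-8-yl}chroman-4-one | O=C1c2c(OCc3ccccc3)cc(OCc3ccccc3)cc2O[C@@H](c2ccc(OCc3ccccc3)cc2)[C@@H]1c1c(O)cc(O)c2c(=O)cc(-c3ccc(OCc4ccccc4)cc3)oc12 | intermediate
26 | 8-{(2R,3S)-5,7-bis(benzyloxy)-2-[4-(benzyloxy)phenyl]-4-oxochroman-3-yl}-2-[4-(benzyloxy)phenyl]-5-hydroxy-4-oxo-4H-chromen-7-yl hydrogen sulfate (handled as sodium salt) | O=C1c2c(OCc3ccccc3)cc(OCc3ccccc3)cc2O[C@@H](c2ccc(OCc3ccccc3)cc2)[C@@H]1c1c(OS(=O)(=O)O)cc(O)c2c(=O)cc(-c3ccc(OCc4ccccc4)cc3)oc12 | intermediate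
27 | 8-[(2R,3S)-5,7-dihydroxy-2-(4-hydroxyphenyl)-4-oxochroman-3-yl]-5-hydroxy-2-(4-hydroxyphenyl)-4-oxo-4H-chromen-7-yl hydrogen sulfate (CNP0271389.1) | O=C1c2c(O)cc(O)cc2O[C@@H](c2ccc(O)cc2)[C@@H]1c1c(OS(=O)(=O)O)cc(O)c2c(=O)cc(-c3ccc(O)cc3)oc12 | target

## Step count and risks

Total step count: 14. Longest linear sequence: 14 steps (1 → 4 → 10 → 14 → 17 → 21 → 24 → 27); compounds 5, 12, 18 and 22 enter as purchased materials.

**Step 11 (proposed new method).**
- What may go wrong: poor facial selectivity, because the α-aryl enone lacks the second carbonyl that anchors the catalyst in the precedent; slow closure of a hindered acceptor; erosion of enantiopurity by catalyst-mediated retro-oxa-Michael opening of a product whose C3–H is doubly activated.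
- Fallback (known chemistry): chalcone 23 is cyclised with an achiral tertiary amine (Et3N, toluene) to the racemic trans ketone, that is 24 together with (2S,3R)-5,7-bis(benzyloxy)-2-[4-(benzyloxy)phenyl]-3-{2-[4-(benzyloxy)phenyl]-5-hydroxy-4-oxo-7-(triisopropylsilyloxy)-4H-chromen-8-yl}chroman-4-one F1. The enantiomers are separated by preparative chromatography on a polysaccharide chiral stationary phase. The unwanted enantiomer is racemised with base through ring opening and reclosure and recycled. The fallback sets out from 23 and rejoins the route at 24.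

**Step 2 (key step).**
- What may go wrong: sluggish electrocyclic opening of the vinylogous ester 5; dimerisation of ketene 6; acylation of the product phenol by 6; thermal isomerisation of the skipped enyne in 4.
- Fallback: the same ketene 6 is generated at room temperature by photochemical Wolff rearrangement, keeping the same bond formations. 3-Ethoxybut-3-en-2-one F2 (from 1-ethoxyvinyllithium and N-methoxy-N-methylacetamide) is converted by detrifluoroacetylative diazo transfer into 1-diazo-3-ethoxybut-3-en-2-one F3. F3 is irradiated in the presence of siloxyalkyne 4 and the mixture is then warmed to complete the electrocyclic cascade. The fallback sets out from 4 and returns at 10.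

**Step 10.**
- What may go wrong: amine-mediated cyclisation of the chalcone to racemic flavanone during the condensation; slow condensation at the hindered methylene.
- Fallback: the order of unmasking and condensation is reversed. Ketone 20, which has no free ortho phenol and cannot cyclise, is condensed with 22 (pyrrolidine, AcOH, toluene, reflux with water removal) to (E)-3-[4-(benzyloxy)phenyl]-2-{2-[4-(benzyloxy)phenyl]-5-hydroxy-4-oxo-7-(triisopropylsilyloxy)-4H-chromen-8-yl}-1-[2,4,6-tris(benzyloxy)phenyl]prop-2-en-1-one F4. Chelation-controlled mono-debenzylation with BCl3 (2.2 equiv, CH2Cl2, −78 °C, cold quench) then gives 23. The fallback sets out from 20 and returns at 23.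

**Step 5.**
- What may go wrong: loss of the benzyl ether or the silyl ether if free BCl3 is present; incomplete de-ethylation, since ethyl is a slower substitution partner than methyl.
- Fallback: both alkyl groups are removed on purpose with excess BCl3 and pentamethylbenzene to give 8-allyl-5-hydroxy-2-(4-hydroxyphenyl)-7-(triisopropylsilyloxy)-4H-chromen-4-one F5. The non-chelated 4'''-hydroxyl is then re-benzylated under Mitsunobu conditions (BnOH, PPh3, diisopropyl azodicarboxylate); the chelated 5''-hydroxyl does not react. The fallback sets out from 14 and returns at 15.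

**Step 3.**
- What may go wrong: acylation at the other free ring carbon, O-acetylation, Lewis-acid loss of the silyl group, or acid-promoted addition of the phenol to the allyl double bond.
- Fallback: phenol 10 undergoes ortho-specific Casnati–Skattebøl formylation (MgCl2, Et3N, paraformaldehyde, MeCN, reflux) to 3-allyl-6-ethoxy-2-hydroxy-4-(triisopropylsilyloxy)benzaldehyde F6. Addition of lithium [4-(benzyloxy)phenyl]acetylide gives racemic 1-[3-allyl-6-ethoxy-2-hydroxy-4-(triisopropylsilyloxy)phenyl]-3-[4-(benzyloxy)phenyl]prop-2-yn-1-ol F7. MnO2 oxidation gives 1-[3-allyl-6-ethoxy-2-hydroxy-4-(triisopropylsilyloxy)phenyl]-3-[4-(benzyloxy)phenyl]prop-2-yn-1-one F8, and diethylamine-mediated 6-endo cyclisation gives flavone 14. The fallback sets out from 10 and returns at 14, bypassing 11 and 13.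

## Further compounds

F1 | step 11 | (2S,3R)-5,7-bis(benzyloxy)-2-[4-(benzyloxy)phenyl]-3-{2-[4-(benzyloxy)phenyl]-5-hydroxy-4-oxo-7-(triisopropylsilyloxy)-4H-chromen-8-yl}chroman-4-one | O=C1c2c(OCc3ccccc3)cc(OCc3ccccc3)cc2O[C@H](c2ccc(OCc3ccccc3)cc2)[C@H]1c1c(O[Si](C(C)C)(C(C)C)C(C)C)cc(O)c2c(=O)cc(-c3ccc(OCc4ccccc4)cc3)oc12
F2 | step 2 | 3-ethoxybut-3-en-2-one | C=C(OCC)C(C)=O
F3 | step 2 | 1-diazo-3-ethoxybut-3-en-2-one | C=C(OCC)C(=O)C=[N+]=[N-]
F4 | step 10 | (E)-3-[4-(benzyloxy)phenyl]-2-{2-[4-(benzyloxy)phenyl]-5-hydroxy-4-oxo-7-(triisopropylsilyloxy)-4H-chromen-8-yl}-1-[2,4,6-tris(benzyloxy)phenyl]prop-2-en-1-one | O=C(c1c(OCc2ccccc2)cc(OCc2ccccc2)cc1OCc1ccccc1)/C(=C/c1ccc(OCc2ccccc2)cc1)c1c(O[Si](C(C)C)(C(C)C)C(C)C)cc(O)c2c(=O)cc(-c3ccc(OCc4ccccc4)cc3)oc12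
F5 | step 5 | 8-allyl-5-hydroxy-2-(4-hydroxyphenyl)-7-(triisopropylsilyloxy)-4H-chromen-4-one | O=c1cc(-c2ccc(O)cc2)oc2c(CC=C)c(O[Si](C(C)C)(C(C)C)C(C)C)cc(O)c12
F6 | step 3 | 3-allyl-6-ethoxy-2-hydroxy-4-(triisopropylsilyloxy)benzaldehyde | O=Cc1c(O)c(CC=C)c(O[Si](C(C)C)(C(C)C)C(C)C)cc1OCC
F7 | step 3 | 1-[3-allyl-6-ethoxy-2-hydroxy-4-(triisopropylsilyloxy)phenyl]-3-[4-(benzyloxy)phenyl]prop-2-yn-1-ol (racemic) | OC(C#Cc1ccc(OCc2ccccc2)cc1)c1c(O)c(CC=C)c(O[Si](C(C)C)(C(C)C)C(C)C)cc1OCC
F8 | step 3 | 1-[3-allyl-6-ethoxy-2-hydroxy-4-(triisopropylsilyloxy)phenyl]-3-[4-(benzyloxy)phenyl]prop-2-yn-1-one | O=C(C#Cc1ccc(OCc2ccccc2)cc1)c1c(O)c(CC=C)c(O[Si](C(C)C)(C(C)C)C(C)C)cc1OCC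
A1 | alternative 1 | (E)-3-[4-(benzyloxy)phenyl]-2-{5-(benzyloxy)-2-[4-(benzyloxy)phenyl]-7-(methoxymethoxy)-4-oxo-4H-chromen-8-yl}acrylic acid | OC(=O)/C(=C/c1ccc(OCc2ccccc2)cc1)c1c(OCOC)cc(OCc2ccccc2)c2c(=O)cc(-c3ccc(OCc4ccccc4)cc3)oc12
A2 | alternative 1 | 3,5-bis(benzyloxy)benzyne | C1#CC(OCc2ccccc2)=CC(OCc2ccccc2)=C1
A3 | alternative 1 | (E)-1-[2,4-bis(benzyloxy)-6-hydroxyphenyl]-3-[4-(benzyloxy)phenyl]-2-{5-(benzyloxy)-2-[4-(benzyloxy)phenyl]-7-(methoxymethoxy)-4-oxo-4H-chromen-8-yl}prop-2-en-1-one | O=C(c1c(O)cc(OCc2ccccc2)cc1OCc1ccccc1)/C(=C/c1ccc(OCc2ccccc2)cc1)c1c(OCOC)cc(OCc2ccccc2)c2c(=O)cc(-c3ccc(OCc4ccccc4)cc3)oc12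
A4 | alternative 2 | benzyl 4-{(R)-[3,5-bis(benzyloxy)phenoxy][(3S)-5-(benzyloxy)-8-[4-(benzyloxy)phenyl]-2,6-dioxo-2,3-dihydro-6H-furo[2,3-h]chromen-3-yl]methyl}phenyl carbonate (lactone between O7'' and the C4 carboxyl) | O=C1Oc2cc(OCc3ccccc3)c3c(=O)cc(-c4ccc(OCc5ccccc5)cc4)oc3c2[C@H]1[C@@H](Oc1cc(OCc2ccccc2)cc(OCc2ccccc2)c1)c1ccc(OC(=O)OCc2ccccc2)cc1
A5 | alternative 2 | benzyl 4-{(2R,3S)-5,7-bis(benzyloxy)-3-[5-(benzyloxy)-2-[4-(benzyloxy)phenyl]-7-hydroxy-4-oxo-4H-chromen-8-yl]-4-oxochroman-2-yl}phenyl carbonate | O=C1c2c(OCc3ccccc3)cc(OCc3ccccc3)cc2O[C@@H](c2ccc(OC(=O)OCc3ccccc3)cc2)[C@@H]1c1c(O)cc(OCc2ccccc2)c2c(=O)cc(-c3ccc(OCc4ccccc4)cc3)oc12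
A6 | alternative 3 | 2,4-bis(benzyloxy)-6-hydroxybenzaldehyde | O=Cc1c(O)cc(OCc2ccccc2)cc1OCc1ccccc1
A7 | alternative 3 | 5-(benzyloxy)-2-[4-(benzyloxy)phenyl]-8-[(E)-4-(benzyloxy)styryl]-4-oxo-4H-chromen-7-yl 2,2,2-trichloroethyl sulfate | O=c1cc(-c2ccc(OCc3ccccc3)cc2)oc2c(/C=C/c3ccc(OCc4ccccc4)cc3)c(OS(=O)(=O)OCC(Cl)(Cl)Cl)cc(OCc3ccccc3)c12
A8 | alternative 3 | 3,5-bis(benzyloxy)-6-(methoxymethylene)cyclohexa-2,4-dien-1-one | COC=C1C(=O)C=C(OCc2ccccc2)C=C1OCc1ccccc1
A9 | alternative 3 | 8-{(2R,3R,4R)-5,7-bis(benzyloxy)-2-[4-(benzyloxy)phenyl]-4-methoxychroman-3-yl}-5-(benzyloxy)-2-[4-(benzyloxy)phenyl]-4-oxo-4H-chromen-7-yl 2,2,2-trichloroethyl sulfate | CO[C@H]1c2c(OCc3ccccc3)cc(OCc3ccccc3)cc2O[C@@H](c2ccc(OCc3ccccc3)cc2)[C@@H]1c1c(OS(=O)(=O)OCC(Cl)(Cl)Cl)cc(OCc2ccccc2)c2c(=O)cc(-c3ccc(OCc4ccccc4)cc3)oc12
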